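**Plan**

- Cuts: the C8–OOH bond (ene reaction, last); the C1–C14 bond, which opens the 14-membered ring; C13–C14 and the C11/C12 epoxide oxygen; the lactone C1=C15 and C16–O bonds; C1–C2. What remains is (2E,6E)-farnesol as C2–C13 with C18–C20.
- Forward: the alcohol end of the farnesol chain becomes the C3/C4 diol unit and then the six-membered unsaturated lactone. The far end becomes the C11/C12 epoxide and the C14 iodide. The 14-membered ring closes next and the hydroperoxide is added last.
- Stereochemistry: C4 and C11/C12 come from two Katsuki–Sharpless epoxidations with L-(+)-DET. C3 is set by SN2 inversion through a cyclic carbonate, C1 by the C3 tether in the ring closure, C15 by equilibration, and C8 by the open face of the ring alkene.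
- Enabling feature: C1 is the β-carbon of the δ-lactone ring (O–C16–C15–C1–C2–C3) and stands 1,3 to C3, the ring carbon that carries the C4–C14 chain. A radical at C14 can therefore add to the C15=C1 bond from the chain's own face and give the cis-1,3 fusion of lactone and 14-membered ring.

Key step: step 12

Numbering: cembrane numbering is used for all intermediates (ring C1–C14; C15 on C1 carries methyl C17 and carbonyl C16, which is bound through oxygen to C3; methyls C18, C19, C20 on C4, C8, C12).

Assumption: the 15S lactone (methyl trans to C14, equatorial) is the more stable C15 epimer, and the open face of the 7,8-alkene in 21 is the one that leads to 8R.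

**Route**

Step 1
Reactants: 1 (2E,6E)-farnesol
Product: 2 (2S,3S)-2,3-epoxyfarnesol
Conditions: Ti(OiPr)4 (5 mol %), L-(+)-DET (7 mol %), t-BuOOH, 4 Å MS, CH2Cl2, −20 °C
Reagents that add atoms: tert-butyl hydroperoxide, CC(C)(C)OO
Why: Katsuki–Sharpless asymmetric epoxidation acts on the allylic alcohol only; with L-(+)-DET the titanium–tartrate complex should deliver oxygen to the face that gives the (2S,3S)-epoxide (the sense known for geraniol), which fixes the future C4 as S and leaves the two remote alkenes untouched.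

Step 2
Reactants: 2 (2S,3S)-2,3-epoxyfarnesol
Product: 4 (2R,3S,6E)-3,7,11-trimethyldodeca-6,10-diene-1,2,3-triol, via cyclic carbonate 3 (not isolated)
Conditions: Cs2CO3, CO2 (1 atm), 3 Å MS, DMF, 50 °C; then MeOH, 23 °C
Reagents that add atoms: carbon dioxide, O=C=O
Why: Carboxylation of the primary alkoxide and intramolecular 5-exo SN2 opening of the epoxide by the carbonate oxygen (epoxy alcohol to cyclic carbonate transposition) should invert C2, the future C3, while the tertiary C–O bond is kept, and base-catalysed methanolysis (transesterification) then frees the anti triol; attack at the tertiary carbon, which would give the enantiomer, is not expected under basic conditions.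

Step 3
Reactants: 4 (2R,3S,6E)-3,7,11-trimethyldodeca-6,10-diene-1,2,3-triol
Product: 6 (2S,5E)-6,10-dimethyl-2-[(2R)-oxiran-2-yl]undeca-5,9-dien-2-ol, via primary tosylate 5 (not isolated)
Conditions: TsCl (1.05 equiv), Bu2SnO (2 mol %), Et3N, CH2Cl2, 0 °C; then K2CO3, MeOH, 0 °C
Reagents that add atoms: none
Why: Tin-acetal-catalysed sulfonylation should select the primary hydroxyl of the 1,2-diol, and the secondary alkoxide then displaces the tosylate (3-exo-tet Williamson closure) with retention at the carbinol carbon; the mild, cold base is chosen so that the tertiary hydroxyl stays protonated and no Payne rearrangement leads back to 2.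

Step 4
Reactants: 6 (2S,5E)-6,10-dimethyl-2-[(2R)-oxiran-2-yl]undeca-5,9-dien-2-ol; 7 vinylmagnesium bromide
Product: 8 (4R,5S,8E)-5,9,13-trimethyltetradeca-1,8,12-triene-4,5-diol
Conditions: 7 (3.5 equiv), CuI (15 mol %), THF, −40 → 0 °C
Reagents that add atoms: vinylmagnesium bromide 7, C=C[Mg]Br
Why: Copper-catalysed Grignard opening of a terminal epoxide at its unsubstituted carbon, expected to be faster at low temperature than any epoxide migration, adds C1 without touching a stereocentre.

Step 5
Reactants: 8 (4R,5S,8E)-5,9,13-trimethyltetradeca-1,8,12-triene-4,5-diol; 9 methacryloyl chloride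
Product: 10 (4R,5S,8E)-5-hydroxy-5,9,13-trimethyltetradeca-1,8,12-trien-4-yl 2-methylprop-2-enoate
Conditions: 9 (1.3 equiv), Et3N, DMAP (10 mol %), CH2Cl2, 0 °C
Reagents that add atoms: methacryloyl chloride 9, CC(=C)C(Cl)=O
Why: DMAP-catalysed acylation (esterification) should take place at the secondary hydroxyl because the neighbouring tertiary hydroxyl is too hindered to react with the acylpyridinium ion.

Step 6
Reactants: 10 (4R,5S,8E)-5-hydroxy-5,9,13-trimethyltetradeca-1,8,12-trien-4-yl 2-methylprop-2-enoate
Product: 11 (6R)-6-[(2S,5E)-2-hydroxy-6,10-dimethylundeca-5,9-dien-2-yl]-3-methyl-5,6-dihydro-2H-pyran-2-one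
Conditions: Grubbs second-generation catalyst (5 mol %), CH2Cl2 (5 mM), 40 °C
Reagents that add atoms: none
Why: Ring-closing metathesis: the ruthenium carbene forms at the monosubstituted alkene and should close the six-membered ring onto the methacrylate (C1=C15) with loss of ethylene, whereas the trisubstituted 7,8- and 11,12-alkenes could react only through a seven-membered or larger ring and a disubstituted carbene.

Step 7
Reactants: 11 (6R)-6-[(2S,5E)-2-hydroxy-6,10-dimethylundeca-5,9-dien-2-yl]-3-methyl-5,6-dihydro-2H-pyran-2-one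
Product: 12 (6R)-6-[(2S,5E,9E)-2,11-dihydroxy-6,10-dimethylundeca-5,9-dien-2-yl]-3-methyl-5,6-dihydro-2H-pyran-2-one
Conditions: SeO2 (0.3 equiv), t-BuOOH (3 equiv), salicylic acid (10 mol %), CH2Cl2, 23 °C
Reagents that add atoms: selenium dioxide, O=[Se]=O; tert-butyl hydroperoxide, CC(C)(C)OO
Why: Selenium dioxide allylic oxidation (ene reaction, then [2,3]-sigmatropic shift of the allylseleninic acid) is known to select the E-methyl group of a terminal isopropylidene unit, so C13 should be hydroxylated with E geometry while the electron-poor lactone alkene is inert and the 7,8-alkene reacts more slowly.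

Step 8
Reactants: 12 (6R)-6-[(2S,5E,9E)-2,11-dihydroxy-6,10-dimethylundeca-5,9-dien-2-yl]-3-methyl-5,6-dihydro-2H-pyran-2-one
Product: 13 (6R)-6-[(2S,5E)-2-hydroxy-8-[(2S,3S)-3-(hydroxymethyl)-3-methyloxiran-2-yl]-6-methyloct-5-en-2-yl]-3-methyl-5,6-dihydro-2H-pyran-2-one
Conditions: Ti(OiPr)4 (10 mol %), L-(+)-DET (14 mol %), t-BuOOH, 4 Å MS, CH2Cl2, −20 °C
Reagents that add atoms: tert-butyl hydroperoxide, CC(C)(C)OO
Why: Second Katsuki–Sharpless epoxidation, now steered by the C13 hydroxyl: for this E-2-methyl allylic alcohol L-(+)-DET should give the (11S,12S)-epoxide, and neither the isolated 7,8-alkene nor the conjugated lactone alkene reacts with the titanium peroxide.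

Step 9
Reactants: 13 (6R)-6-[(2S,5E)-2-hydroxy-8-[(2S,3S)-3-(hydroxymethyl)-3-methyloxiran-2-yl]-6-methyloct-5-en-2-yl]-3-methyl-5,6-dihydro-2H-pyran-2-one; 14 (chloromethyl)(isopropoxy)dimethylsilane
Product: 17 (6R)-6-[(2S,5E)-2-hydroxy-8-[(2S,3S)-3-{2-[dimethyl(propan-2-yloxy)silyl]ethyl}-3-methyloxiran-2-yl]-6-methyloct-5-en-2-yl]-3-methyl-5,6-dihydro-2H-pyran-2-one, via triflate 15 (not isolated), via Grignard reagent 16 (not isolated)
Conditions: Tf2O (1.05 equiv), 2,6-lutidine, CH2Cl2, −78 °C; then 16 (from 14, Mg, THF; 3 equiv), CuI (10 mol %), THF, −78 → −40 °C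
Reagents that add atoms: (chloromethyl)(isopropoxy)dimethylsilane 14, CC(C)O[Si](C)(C)CCl
Why: Copper-catalysed coupling of a primary triflate with a Grignard reagent (SN2 at C13) adds C14 as a masked hydroxymethyl group; at −78 °C the triflate should be displaced far faster than the trisubstituted epoxide or the hindered lactone can react, no stereocentre is involved, and the extra carbon places the later radical one atom away from the epoxide.

Step 10
Reactants: 17 (6R)-6-[(2S,5E)-2-hydroxy-8-[(2S,3S)-3-{2-[dimethyl(propan-2-yloxy)silyl]ethyl}-3-methyloxiran-2-yl]-6-methyloct-5-en-2-yl]-3-methyl-5,6-dihydro-2H-pyran-2-one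
Product: 18 (6R)-6-[(2S,5E)-2-hydroxy-8-[(2S,3S)-3-(2-hydroxyethyl)-3-methyloxiran-2-yl]-6-methyloct-5-en-2-yl]-3-methyl-5,6-dihydro-2H-pyran-2-one
Conditions: 30% H2O2, KF, KHCO3, THF/MeOH, 23 °C
Reagents that add atoms: hydrogen peroxide, OO
Why: Tamao–Kumada oxidation: hydroperoxide adds to the fluoride-activated alkoxysilane and the primary alkyl group migrates from silicon to oxygen, which turns the C14–Si bond into C14–OH under buffered conditions that a lactone, an epoxide and a trisubstituted alkene should tolerate.

Step 11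
Reactants: 18 (6R)-6-[(2S,5E)-2-hydroxy-8-[(2S,3S)-3-(2-hydroxyethyl)-3-methyloxiran-2-yl]-6-methyloct-5-en-2-yl]-3-methyl-5,6-dihydro-2H-pyran-2-one
Product: 19 (6R)-6-[(2S,5E)-2-hydroxy-8-[(2S,3S)-3-(2-iodoethyl)-3-methyloxiran-2-yl]-6-methyloct-5-en-2-yl]-3-methyl-5,6-dihydro-2H-pyran-2-one
Conditions: I2, PPh3, imidazole, CH2Cl2, 0 °C
Reagents that add atoms: iodine, II
Why: Appel-type iodination (alkoxyphosphonium salt, then SN2 by iodide) converts the only primary alcohol; the tertiary hydroxyl does not react and imidazole keeps the medium non-acidic for the epoxide.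

Step 12
Reactants: 19 (6R)-6-[(2S,5E)-2-hydroxy-8-[(2S,3S)-3-(2-iodoethyl)-3-methyloxiran-2-yl]-6-methyloct-5-en-2-yl]-3-methyl-5,6-dihydro-2H-pyran-2-one
Product: 21 (1R,3R,4S,7E,11S,12S,15S)-11,12-epoxy-4-hydroxycembr-7-en-16,3-olide, via 15-epi lactone 20 (not isolated)
Conditions: 4CzIPN (5 mol %), Et3N (5 equiv), t-BuOH/H2O 9:1 (1 mM), 450 nm LEDs, 25 °C, Ar; then evaporate, DBU (1 equiv), PhMe, 100 °C
Reagents that add atoms: none
Why: Under 4CzIPN photocatalysis triethylamine gives an α-aminoalkyl radical that abstracts the iodine atom from C14, the nucleophilic primary radical adds to C1, the β-carbon of the unsaturated lactone, and the tertiary α-acyl radical at C15 is reduced to the enolate and protonated by water, so that no stoichiometric hydrogen-atom donor competes with a slow closure; the closest known reaction type is the reductive (Giese) radical macrocyclization of ω-iodoalkyl acrylates and enones. The new bond closes the 14-membered carbocycle in the 14-exo-trig sense (C15 stays outside the new ring), which, counted through the ester linkage C3–O–C16–C15, is the 16-endo mode of those macrolide-forming closures. C1 is controlled by the tether: the chain leaves C3 on one face of the nearly flat lactone and, with only C2 between C3 and C1 and with the 7E-alkene and the trans-epoxide stiffening the eleven-atom bridge, C14 is expected to reach the π-lobe of C1 on that same face, which gives the cis-1,3 fusion that an external reagent adding anti to the C3 substituent would not give. C15 is not left to kinetic protonation: DBU equilibrates the α-methyl lactone, and the fraction formed as 20 should be converted into the 15S epimer with the methyl group trans to C14 and equatorial. The step needs ring closure to outrun loss of the radical, which is served by 1 mM concentration, a medium without weak C–H bonds and the trans-epoxide, which keeps C14 from reaching the 7,8-alkene or the C9/C10 hydrogens through small cyclic transition states; the free C4 hydroxyl, the epoxide and the electron-rich alkene do not react with a nucleophilic alkyl radical.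

Step 13
Reactants: 21 (1R,3R,4S,7E,11S,12S,15S)-11,12-epoxy-4-hydroxycembr-7-en-16,3-olide
Product: 22 (1R,3R,4S,6E,8R,11S,12S,15S)-11,12-epoxy-8-hydroperoxy-4-hydroxycembr-6-en-16,3-olide
Conditions: O2, methylene blue (2 mol %), CH2Cl2, 0 °C, white LEDs; no reductive work-up
Reagents that add atoms: oxygen, O=O
Why: Schenck ene reaction: singlet oxygen, an electrophile, should react only with the trisubstituted 7,8-alkene, bond to C8 and take a hydrogen from C6 on the same face so that the double bond moves to C6=C7 with E geometry; the cis effect limits abstraction to C6 and the C19 methyl group, the 8R configuration is expected from attack on the open outer face of the ring alkene, and leaving out any reductant keeps the hydroperoxide.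

**Compound list**

1 | (2E,6E)-farnesol | CC(C)=CCC/C(C)=C/CC/C(C)=C/CO | starting material
2 | (2S,3S)-2,3-epoxyfarnesol, [(2S,3S)-3-[(3E)-4,8-dimethylnona-3,7-dien-1-yl]-3-methyloxiran-2-yl]methanol | CC(C)=CCC/C(C)=C/CC[C@]1(C)O[C@H]1CO | intermediate
3 | cyclic carbonate formed in situ, (4R)-4-[(2S,5E)-2-hydroxy-6,10-dimethylundeca-5,9-dien-2-yl]-1,3-dioxolan-2-one | CC(C)=CCC/C(C)=C/CC[C@](C)(O)[C@H]1COC(=O)O1 | intermediate
4 | (2R,3S,6E)-3,7,11-trimethyldodeca-6,10-diene-1,2,3-triol | CC(C)=CCC/C(C)=C/CC[C@](C)(O)[C@H](O)CO | intermediate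
5 | primary tosylate formed in situ, (2R,3S,6E)-2,3-dihydroxy-3,7,11-trimethyldodeca-6,10-dien-1-yl 4-methylbenzenesulfonate | CC(C)=CCC/C(C)=C/CC[C@](C)(O)[C@H](O)COS(=O)(=O)c1ccc(C)cc1 | intermediate
6 | (2S,5E)-6,10-dimethyl-2-[(2R)-oxiran-2-yl]undeca-5,9-dien-2-ol | CC(C)=CCC/C(C)=C/CC[C@](C)(O)[C@H]1CO1 | intermediate
7 | vinylmagnesium bromide | C=C[Mg]Br | starting material
8 | (4R,5S,8E)-5,9,13-trimethyltetradeca-1,8,12-triene-4,5-diol | C=CC[C@@H](O)[C@@](C)(O)CC/C=C(\C)CCC=C(C)C | intermediate
9 | methacryloyl chloride | CC(=C)C(Cl)=O | starting material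
10 | (4R,5S,8E)-5-hydroxy-5,9,13-trimethyltetradeca-1,8,12-trien-4-yl 2-methylprop-2-enoate | C=CC[C@@H](OC(=O)C(C)=C)[C@@](C)(O)CC/C=C(\C)CCC=C(C)C | intermediate
11 | (6R)-6-[(2S,5E)-2-hydroxy-6,10-dimethylundeca-5,9-dien-2-yl]-3-methyl-5,6-dihydro-2H-pyran-2-one | CC1=CC[C@@H](OC1=O)[C@@](C)(O)CC/C=C(\C)CCC=C(C)C | intermediate
12 | (6R)-6-[(2S,5E,9E)-2,11-dihydroxy-6,10-dimethylundeca-5,9-dien-2-yl]-3-methyl-5,6-dihydro-2H-pyran-2-one | CC1=CC[C@@H](OC1=O)[C@@](C)(O)CC/C=C(\C)CC/C=C(\C)CO | intermediate
13 | (6R)-6-[(2S,5E)-2-hydroxy-8-[(2S,3S)-3-(hydroxymethyl)-3-methyloxiran-2-yl]-6-methyloct-5-en-2-yl]-3-methyl-5,6-dihydro-2H-pyran-2-one | CC1=CC[C@@H](OC1=O)[C@@](C)(O)CC/C=C(\C)CC[C@@H]1O[C@@]1(C)CO | intermediate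
14 | (chloromethyl)(isopropoxy)dimethylsilane | CC(C)O[Si](C)(C)CCl | starting material
15 | C13 triflate of 13 formed in situ, [(2S,3S)-3-{(3E,6S)-6-hydroxy-3-methyl-6-[(2R)-5-methyl-6-oxo-3,6-dihydro-2H-pyran-2-yl]hept-3-en-1-yl}-2-methyloxiran-2-yl]methyl trifluoromethanesulfonate | CC1=CC[C@@H](OC1=O)[C@@](C)(O)CC/C=C(\C)CC[C@@H]1O[C@@]1(C)COS(=O)(=O)C(F)(F)F | intermediate
16 | [(isopropoxy)dimethylsilyl]methylmagnesium chloride, made in situ from 14 and Mg | CC(C)O[Si](C)(C)C[Mg]Cl | intermediate
17 | (6R)-6-[(2S,5E)-2-hydroxy-8-[(2S,3S)-3-{2-[dimethyl(propan-2-yloxy)silyl]ethyl}-3-methyloxiran-2-yl]-6-methyloct-5-en-2-yl]-3-methyl-5,6-dihydro-2H-pyran-2-one | CC1=CC[C@@H](OC1=O)[C@@](C)(O)CC/C=C(\C)CC[C@@H]1O[C@@]1(C)CC[Si](C)(C)OC(C)C | intermediate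
18 | (6R)-6-[(2S,5E)-2-hydroxy-8-[(2S,3S)-3-(2-hydroxyethyl)-3-methyloxiran-2-yl]-6-methyloct-5-en-2-yl]-3-methyl-5,6-dihydro-2H-pyran-2-one | CC1=CC[C@@H](OC1=O)[C@@](C)(O)CC/C=C(\C)CC[C@@H]1O[C@@]1(C)CCO | intermediate
19 | (6R)-6-[(2S,5E)-2-hydroxy-8-[(2S,3S)-3-(2-iodoethyl)-3-methyloxiran-2-yl]-6-methyloct-5-en-2-yl]-3-methyl-5,6-dihydro-2H-pyran-2-one | CC1=CC[C@@H](OC1=O)[C@@](C)(O)CC/C=C(\C)CC[C@@H]1O[C@@]1(C)CCI | intermediate
20 | 15-epi lactone formed in situ, (1R,3R,4S,7E,11S,12S,15R)-11,12-epoxy-4-hydroxycembr-7-en-16,3-olide | C[C@H]1C(=O)O[C@@H]2C[C@H]1CC[C@]1(C)O[C@H]1CC/C(C)=C/CC[C@]2(C)O | intermediate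
21 | (1R,3R,4S,7E,11S,12S,15S)-11,12-epoxy-4-hydroxycembr-7-en-16,3-olide | C[C@@H]1C(=O)O[C@@H]2C[C@H]1CC[C@]1(C)O[C@H]1CC/C(C)=C/CC[C@]2(C)O | intermediate
22 | (1R,3R,4S,6E,8R,11S,12S,15S)-11,12-epoxy-8-hydroperoxy-4-hydroxycembr-6-en-16,3-olide (CNP0297487.3) | C[C@@H]1C(=O)O[C@@H]2C[C@H]1CC[C@]1(C)O[C@H]1CC[C@@](C)(OO)/C=C/C[C@]2(C)O | target

Total step count: 13
Longest linear sequence: 13 steps (1 to 22)

**Steps most likely to fail**

1. Step 12. Ring closure of the C14 radical onto a β-substituted, α-methylated lactone alkene is slow. Hydrogen abstraction from the amine or the medium (C14–I reduced to C14–H) or intermolecular addition may overtake it, and the chain may deliver C14 to the wrong face of C1. Fallback: the same bond is closed by a reversible polar addition. Setting out from 19, silver nitrite in ether would exchange iodide for nitro to give the primary nitroalkane F1. DBU in dilute acetonitrile would generate the C14 nitronate, whose intramolecular Michael addition to C1 should give the macrocyclic nitro lactone F2 under thermodynamic control of both the ring fusion and C15. Radical denitration (Bu3SnH, AIBN, toluene, 110 °C) would then remove the nitro group, and the sequence comes back to the route at 21.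

2. Step 13. Singlet oxygen may take a hydrogen from the C19 methyl group in place of C6, which gives a secondary C7 hydroperoxide with an exocyclic 8(19)-alkene, and it may attack the other face of the alkene. Fallback: the regioisomer is returned to the route by a reduction and a reductive transposition. Setting out from 21, the 7-hydroperoxy-8(19)-ene F3 that the photooxygenation forms would be reduced with PPh3 to the allylic alcohol F4. Mitsunobu reaction of F4 with 2-nitrobenzenesulfonylhydrazide (PPh3, DEAD, THF, −30 °C) and warming would eliminate the sulfinate and lose N2 from the allylic diazene with 1,3-transposition. This should regenerate the 7E-alkene, so the material comes back to the route at 21 for a second photooxygenation.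

3. Step 9. The copper reagent may open the trisubstituted epoxide or attack the lactone faster than it displaces the triflate at C13, which sits next to a fully substituted carbon, and the triflate may ionise or eliminate before coupling. Fallback: C14 is added as a methylene group without any displacement. Setting out from 13, Dess–Martin oxidation (NaHCO3, CH2Cl2) would give the epoxy aldehyde F5 and Wittig methylenation (Ph3P=CH2, THF, −78 °C) the vinyl epoxide F6. Hydroboration with 9-BBN at the terminal carbon followed by NaBO3 oxidation would give the primary alcohol, and the sequence comes back to the route at 18.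

Further compounds
F1 | step 12 | (6R)-6-[(2S,5E)-2-hydroxy-6-methyl-8-[(2S,3S)-3-methyl-3-(2-nitroethyl)oxiran-2-yl]oct-5-en-2-yl]-3-methyl-5,6-dihydro-2H-pyran-2-one | CC1=CC[C@@H](OC1=O)[C@@](C)(O)CC/C=C(\C)CC[C@@H]1O[C@@]1(C)CC[N+](=O)[O-]
F2 | step 12 | 14-nitro derivative of 21 (both C14 epimers) | C[C@@H]1C(=O)O[C@@H]2C[C@H]1C([N+](=O)[O-])C[C@]1(C)O[C@H]1CC/C(C)=C/CC[C@]2(C)O
F3 | step 13 | 7-hydroperoxy-8(19)-ene regioisomer of 22 (C7 epimers) | C[C@@H]1C(=O)O[C@@H]2C[C@H]1CC[C@]1(C)O[C@H]1CCC(=C)C(OO)CC[C@]2(C)O
F4 | step 13 | 7-hydroxy-8(19)-ene allylic alcohol from F3 (C7 epimers) | C[C@@H]1C(=O)O[C@@H]2C[C@H]1CC[C@]1(C)O[C@H]1CCC(=C)C(O)CC[C@]2(C)O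
F5 | step 9 | C13 aldehyde of 13 (epoxide unchanged) | CC1=CC[C@@H](OC1=O)[C@@](C)(O)CC/C=C(\C)CC[C@@H]1O[C@@]1(C)C=O
F6 | step 9 | 12-vinyl epoxide (C13=C14 alkene) from F5 | CC1=CC[C@@H](OC1=O)[C@@](C)(O)CC/C=C(\C)CC[C@@H]1O[C@@]1(C)C=C
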